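**Target's ledger.** Read target as the main credit in a ledger of the reagent in the second phase: each mole that leaves that phase has to reappear somewhere in the books.

in all of them: substrate 20 mM

| flask | reagent in the second phase | protic impurity | remark | time | volume of the second phase over the first |
|---|---|---|---|---|---|
| grey | 30 mM | 1.4 mM | run made earlier |  |  |
| ochre | 30 mM | 2.2 mM | run made earlier |  |  |
| flask | 30.0 mM | 1.00 mM |  | 40 min | 0.50 |

| grey: time / min | grey: target / % | ochre: time / min | ochre: target / % |
|---|---|---|---|
| 4.00 | 7.5 | 4.00 | 7.5 |
| 12.0 | 21.3 | 12.0 | 21.5 |
| 20.0 | 31.9 | 20.0 | 32.4 |
| 30.0 | 42.3 | 30.0 | 42.3 |

(scatter of a reading: 0.3 percentage points)

- percent here means substrate units held: one side product counts as two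
- in the second phase: reagent in the second phase; everything else is in the first
- charges count per volume of the first phase; a concentration in a rate is the amount of a species over the volume of its own phase; every rate counts per litre of the first phase
- what was read earlier has a scatter of 0.3 percentage points, one standard deviation
- steps that have been proposed: reagent in the reaction phase <-> reagent in the second phase; substrate + reagent in the reaction phase -> target; reagent in the reaction phase + target -> over-reacted product; reagent in the reaction phase + protic impurity -> quenched reagent; substrate + target -> side product
- the earlier runs hold the two phases in the same ratio of volumes as the flask asked about

- west: doubling the amount of reagent in the second phase, all else as stated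
- south-west: doubling the transfer coefficient of the reagent in the second phase, all else as stated

- target at 40 min, in percent of the substrate charged
- the change that raises the amount of target at 40 min, in percent of the substrate charged most ("none" if none brings more than 2 percentage points) (west / south-west / none)
- amount of target at 40 min, in percent of the substrate charged, after south-west

**Drain constant.** Assume transfer is the rate-limiting step, so that the reagent in the second phase leaves first order. Grey's first reading, set against the full charge, gives 0.0125 /min. Put the mean reagent over that interval back in and go round once: 0.0128 /min. This is the drain constant, the fraction of the reagent still in the second phase that crosses per minute.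

**Closing entries.** On this constant grey has drawn a reckoned 9.58 mM by 30.0 min, but its reading shows 8.46 mM as target, which leaves an estimated 1.12 mM for other entries. Ochre, with more protic impurity, reads the same 42.3% at that time, so drop the quenching entry. Let the gap grow with the square of the reagent drawn, a rule of my own for the proposed over-reaction, which takes reagent and target together.

**My reckoning.** On the same constant the flask draws a reckoned 12.0 mM, which closes my books at 51.3% target. South-west, reckoned the same way, draws 19.2 mM and closes at 73.6%. West, reckoned the same way, draws 24.1 mM, more than the substrate charge, so the square rule does not stretch that far, and the reckoned surplus of 4.07 mM can turn target into over-reacted product. Choose south-west.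

**The forecast.** It gives 50.3%, west as the best change and 50.8% after south-west, holding that “transfer is not limiting”.

**The result.** The flask gives 49.3%. The best change is south-west, which reaches 62.5% and gains 13 percentage points, more than the 7.6 points for west.

    reagent in the reaction phase ⇌ reagent in the second phase, rate k1*([reagent in the reaction phase] - [reagent in the second phase]/K1) per volume of the first phase (partition coefficient = 1.90, kL = 2.40 × 10⁻⁴ /s)
    substrate + reagent in the reaction phase → target (k = 1.70 /M/s)
    reagent in the reaction phase + target → over-reacted product (k = 0.250 /M/s)
    reagent in the reaction phase + protic impurity → quenched reagent (k = 0.140 /M/s)
    substrate + target → side product (k = 0.00950 /M/s)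

**Drain again.** The drain constant leaves 59.9% of the reagent in the second phase at 40 min, and the flask holds 54.9%. The neighbour flask with 50 mM of substrate holds about the same, 54.6% of its reagent charge, yet its target stands at 16.7% of its own substrate charged. In the flask at 17.0 min, substrate goes to target 7.6 times faster than to side product. At 40 min the flask still makes target 2.43 times faster than it uses it up.

(Readings and results are calculated on assumed constants.)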